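**Strategy.** Ring B (numbered as its benzoic acid: C1 carboxyl, C2 and C4 hydroxyl, C3 and C6 methyl, C5 the depside oxygen) is disconnected at C3–C4 and C6–C1. Because C5 is an oxygenated carbon lying between the C4 oxygen and the C6 methyl, it is carried as the sp3 CH–O–aroyl carbon of a ketal-masked acetoacetyl chloride that already bears ring A. A TiCl4-mediated [3+3] cycloaromatisation with the bis(silyl) dienol ether of benzyl 3-oxopentanoate acylates the diene terminus, closes ring B and aromatises it in one operation, so the hindered depside ester never has to be made from a hexasubstituted phenol. Hydrogenolysis of three benzyl groups finishes the synthesis.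

Key step: step 14

Remark: 2,6-dihydroxy-4-methylbenzoic acid, allyl acetoacetate and methyl 3-oxopentanoate are taken as catalogue compounds. "Aroyl" always means the ring A acyl group 2-(benzyloxy)-3-(benzyloxycarbonyl)-4-methoxy-6-methylbenzoyl. Compounds with one sp3 stereocentre are racemic, and that centre becomes an arene carbon in step 14.

Step 1
Reactants: 1 methyl 3-oxopentanoate
Product: 2 benzyl 3-oxopentanoate
Conditions: BnOH (1.2 equiv), DMAP (cat.), toluene, reflux with removal of MeOH
Reagents that add atoms: benzyl alcohol, OCc1ccccc1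
Why: Transesterification of a β-keto ester proceeds on heating by DMAP-assisted acyl exchange (or the acylketene pathway), and distilling out methanol pulls it to the benzyl ester.

Step 2
Reactants: 2 benzyl 3-oxopentanoate
Product: 3 benzyl (Z)-3-(trimethylsilyloxy)pent-2-enoate
Conditions: TMSCl, Et3N, toluene, rt
Reagents that add atoms: chlorotrimethylsilane, C[Si](C)(C)Cl
Why: Silyl enol ether formation: the readily enolised β-keto ester is O-silylated under mild amine conditions to the conjugated 3-silyloxy enoate, which sets up γ-deprotonation.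

Step 3
Reactants: 3 benzyl (Z)-3-(trimethylsilyloxy)pent-2-enoate
Product: 5 1-(benzyloxy)-1,3-bis(trimethylsilyloxy)penta-1,3-diene, via lithium dienolate 4 (not isolated)
Conditions: LiN(i-Pr)2, THF, −78 °C; then TMSCl, −78 °C → rt
Reagents that add atoms: chlorotrimethylsilane, C[Si](C)(C)Cl
Why: Kinetic γ-deprotonation of the vinylogous ester by the lithium amide and O-silylation of the ester dienolate is the standard two-stage preparation of 1,3-bis(silyloxy)dienes; the double-bond geometry is irrelevant because both alkenes end up in the arene.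

Step 4
Reactants: 6 2,6-dihydroxy-4-methylbenzoic acid
Product: 7 benzyl 2,6-dihydroxy-4-methylbenzoate
Conditions: BnBr, KHCO3, DMF, 40 °C
Reagents that add atoms: benzyl bromide, BrCc1ccccc1
Why: Carboxylate O-alkylation (SN2): hydrogencarbonate ionises only the strongly acidic carboxyl group, so benzyl bromide esterifies it and the two chelated phenols stay free.

Step 5
Reactants: 7 benzyl 2,6-dihydroxy-4-methylbenzoate
Product: 8 benzyl 2-hydroxy-6-methoxy-4-methylbenzoate
Conditions: MeI (1.05 equiv), K2CO3 (1.1 equiv), acetone, 40 °C
Reagents that add atoms: iodomethane, CI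
Why: Williamson ether synthesis on a mirror-symmetric diol, so either hydroxyl gives the same ether, and one equivalent of MeI should stop at the monoether because the remaining phenol is locked in a hydrogen bond to the ester carbonyl.

Step 6
Reactants: 8 benzyl 2-hydroxy-6-methoxy-4-methylbenzoate
Product: 10 benzyl 3-formyl-2-hydroxy-6-methoxy-4-methylbenzoate, via hydroxymethyl phenol 9 (not isolated)
Conditions: MgCl2 (2 equiv), Et3N (4 equiv), (CH2O)n (6 equiv), MeCN, reflux; 1 M HCl
Reagents that add atoms: paraformaldehyde (as formaldehyde), C=O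
Why: Casnati–Skattebøl ortho-formylation: the magnesium phenoxide delivers formaldehyde only to the one free position ortho to the phenol (C3, also para to the methoxy group), and a second formaldehyde oxidises the benzylic alkoxide by hydride transfer, so C5 cannot compete.

Step 7
Reactants: 10 benzyl 3-formyl-2-hydroxy-6-methoxy-4-methylbenzoate
Product: 11 benzyl 2-(benzyloxy)-3-formyl-6-methoxy-4-methylbenzoate
Conditions: BnBr, K2CO3, DMF, 60 °C
Reagents that add atoms: benzyl bromide, BrCc1ccccc1
Why: Williamson ether synthesis; carbonate in warm DMF breaks the chelate of the doubly flanked phenol, and benzylation masks it before the oxidation and the Lewis-acid step.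

Step 8
Reactants: 11 benzyl 2-(benzyloxy)-3-formyl-6-methoxy-4-methylbenzoate
Product: 12 2-(benzyloxy)-3-(benzyloxycarbonyl)-4-methoxy-6-methylbenzoic acid
Conditions: NaClO2, NaH2PO4, 2-methyl-2-butene (excess), t-BuOH/H2O, rt
Reagents that add atoms: sodium chlorite, [Na+].[O-]Cl=O
Why: Pinnick oxidation: chlorous acid converts the hindered aryl aldehyde to the acid without touching the benzyl ether or ester, and 2-methyl-2-butene intercepts hypochlorous acid before it can chlorinate the electron-rich ring.

Step 9
Reactants: 13 allyl acetoacetate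
Product: 14 allyl 2-chloro-3-oxobutanoate (racemic)
Conditions: SO2Cl2 (1.0 equiv), CH2Cl2, 0 °C → rt
Reagents that add atoms: sulfuryl chloride, O=S(=O)(Cl)Cl
Why: Electrophilic α-chlorination of the enol of a β-keto ester with sulfuryl chloride is much faster at 0 °C than any reaction at the allyl double bond, and one equivalent stops at the monochloride.

Step 10
Reactants: 12 2-(benzyloxy)-3-(benzyloxycarbonyl)-4-methoxy-6-methylbenzoic acid; 14 allyl 2-chloro-3-oxobutanoate
Product: 15 allyl 2-(aroyloxy)-3-oxobutanoate (racemic)
Conditions: Cs2CO3 (0.5 equiv), DMF, 0 °C → rt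
Reagents that add atoms: none
Why: SN2 displacement of the doubly activated α-chloride by a caesium carboxylate gives the α-acyloxy β-keto ester; carboxylate O-alkylation is insensitive to the two ortho substituents of the acid, and half an equivalent of carbonate leaves no base to enolise the product.

Step 11
Reactants: 15 allyl 2-(aroyloxy)-3-oxobutanoate
Product: 16 allyl 2-(aroyloxy)-3,3-(ethylenedioxy)butanoate (racemic)
Conditions: TMSOCH2CH2OTMS, TMSOTf (cat.), CH2Cl2, −78 → 0 °C; pyridine quench
Reagents that add atoms: 1,2-bis(trimethylsilyloxy)ethane, C[Si](C)(C)OCCO[Si](C)(C)C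
Why: Noyori ketalisation: the silyl triflate activates the ketone and the bis-silyl glycol closes the dioxolane irreversibly with loss of hexamethyldisiloxane, under aprotic conditions that spare the esters; masking the ketone here also prevents decarboxylation once the acid is freed.

Step 12
Reactants: 16 allyl 2-(aroyloxy)-3,3-(ethylenedioxy)butanoate
Product: 17 2-(aroyloxy)-3,3-(ethylenedioxy)butanoic acid (racemic)
Conditions: Pd(PPh3)4 (cat.), morpholine, THF, rt; cold aq. KHSO4
Reagents that add atoms: none
Why: Tsuji–Trost-type deallylation: zerovalent palladium ionises the allyl ester to a π-allyl complex that morpholine captures, a neutral cleavage that leaves the ketal, benzyl ether, benzyl ester and aroyl ester intact, which an acid- or base-labile ester could not guarantee.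

Step 13
Reactants: 17 2-(aroyloxy)-3,3-(ethylenedioxy)butanoic acid
Product: 18 2-(aroyloxy)-3,3-(ethylenedioxy)butanoyl chloride (racemic)
Conditions: (COCl)2, DMF (cat.), CH2Cl2, 0 °C → rt; evaporate, use crude
Reagents that add atoms: oxalyl chloride, ClC(=O)C(=O)Cl
Why: Acid chloride formation through the catalytic Vilsmeier-type chloroiminium salt; the ketal-masked acid cannot decarboxylate, the electron-poor dioxolane should tolerate anhydrous HCl, and the volatile by-products allow direct use of the crude chloride.

Step 14
Reactants: 5 1-(benzyloxy)-1,3-bis(trimethylsilyloxy)penta-1,3-diene; 18 2-(aroyloxy)-3,3-(ethylenedioxy)butanoyl chloride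
Product: 21 tribenzyl hypothamnolic acid (free ring B hydroxyls), via open-chain silyl enol ether 19 (not isolated), via cyclohexanedione adduct 20 (not isolated)
Conditions: TiCl4 (2.2 equiv), CH2Cl2, −78 → 0 °C; cold 1 M HCl
Reagents that add atoms: none
Why: TiCl4 activates acid chloride 18 toward the methyl-bearing terminal carbon of diene 5 (future ring B C3), giving silyl enol ether 19 with loss of TMSCl; on warming, TiCl4 opens the dioxolane to an oxocarbenium ion at the methyl-bearing carbon (future C6), which is captured by the central carbon of the remaining silyl enol ether (future C1) in a Mukaiyama-type aldol to give 20, and β-elimination of the titanium glycolate followed by two enolisations delivers the arene. The closest known reaction type is the formal [3+3] cycloaromatisation of 1,3-bis(silyloxy)dienes with ketal-masked β-keto acid chlorides to resorcylates. Ring B closes in a 6-(enolendo)-exo-trig mode, the enol carbon attacking the exocyclic C=O+ bond. No stereocentre survives, since the racemic centre of 18 and the centres formed in 19 and 20 all become sp2 arene carbons. The regiochemistry that is needed (diene terminus to the acyl carbon, central carbon to the ketal carbon) rests on the reactivity order at −78 °C, where the acid chloride is the only electrophile and the diene terminus the best nucleophile, the ketal ionising only afterwards. The aroyloxy group should be retained because it sits alpha, not beta, to every enolisable carbonyl, so no elimination pathway exists, and its di-ortho-substituted acyl group resists transfer to the neighbouring phenol.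

Step 15
Reactants: 21 tribenzyl hypothamnolic acid
Product: 22 hypothamnolic acid
Conditions: H2 (1 atm), Pd/C (10%), EtOAc, rt
Reagents that add atoms: none
Why: Catalytic hydrogenolysis cleaves the two benzyl esters and the aryl benzyl ether at room temperature under neutral conditions, so the depside ester and the decarboxylation-prone hydroxy acids are not exposed to acid, base or heat.

**Compound list**

1 | methyl 3-oxopentanoate | CCC(=O)CC(=O)OC | starting material
2 | benzyl 3-oxopentanoate | CCC(=O)CC(=O)OCc1ccccc1 | intermediate
3 | benzyl (Z)-3-(trimethylsilyloxy)pent-2-enoate (Z drawn; either isomer serves) | CC/C(O[Si](C)(C)C)=C/C(=O)OCc1ccccc1 | intermediate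
4 | lithium 1-(benzyloxy)-3-(trimethylsilyloxy)penta-1,3-dien-1-olate (geometry as drawn, not critical) | C/C=C(\O[Si](C)(C)C)/C=C(\OCc1ccccc1)[O-].[Li+] | intermediate (not isolated)
5 | (1E,3Z)-1-(benzyloxy)-1,3-bis(trimethylsilyloxy)penta-1,3-diene (one isomer drawn; any isomer serves) | C/C=C(\O[Si](C)(C)C)/C=C(\OCc1ccccc1)O[Si](C)(C)C | intermediate
6 | 2,6-dihydroxy-4-methylbenzoic acid | Cc1cc(O)c(C(=O)O)c(O)c1 | starting material
7 | benzyl 2,6-dihydroxy-4-methylbenzoate | Cc1cc(O)c(C(=O)OCc2ccccc2)c(O)c1 | intermediate
8 | benzyl 2-hydroxy-6-methoxy-4-methylbenzoate | COc1cc(C)cc(O)c1C(=O)OCc1ccccc1 | intermediate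
9 | benzyl 2-hydroxy-3-(hydroxymethyl)-6-methoxy-4-methylbenzoate (present as its magnesium salt) | COc1cc(C)c(CO)c(O)c1C(=O)OCc1ccccc1 | intermediate (not isolated)
10 | benzyl 3-formyl-2-hydroxy-6-methoxy-4-methylbenzoate | COc1cc(C)c(C=O)c(O)c1C(=O)OCc1ccccc1 | intermediate
11 | benzyl 2-(benzyloxy)-3-formyl-6-methoxy-4-methylbenzoate | COc1cc(C)c(C=O)c(OCc2ccccc2)c1C(=O)OCc1ccccc1 | intermediate
12 | 2-(benzyloxy)-3-(benzyloxycarbonyl)-4-methoxy-6-methylbenzoic acid (ring A acid) | COc1cc(C)c(C(=O)O)c(OCc2ccccc2)c1C(=O)OCc1ccccc1 | intermediate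
13 | allyl acetoacetate (allyl 3-oxobutanoate) | CC(=O)CC(=O)OCC=C | starting material
14 | allyl 2-chloro-3-oxobutanoate, racemic | CC(=O)C(Cl)C(=O)OCC=C | intermediate
15 | allyl 2-(aroyloxy)-3-oxobutanoate, racemic | CC(=O)C(OC(=O)c1c(C)cc(OC)c(C(=O)OCc2ccccc2)c1OCc1ccccc1)C(=O)OCC=C | intermediate
16 | allyl 2-(aroyloxy)-3,3-(ethylenedioxy)butanoate, racemic | CC1(OCCO1)C(OC(=O)c1c(C)cc(OC)c(C(=O)OCc2ccccc2)c1OCc1ccccc1)C(=O)OCC=C | intermediate
17 | 2-(aroyloxy)-3,3-(ethylenedioxy)butanoic acid, racemic | CC1(OCCO1)C(OC(=O)c1c(C)cc(OC)c(C(=O)OCc2ccccc2)c1OCc1ccccc1)C(=O)O | intermediate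
18 | 2-(aroyloxy)-3,3-(ethylenedioxy)butanoyl chloride, racemic | CC1(OCCO1)C(OC(=O)c1c(C)cc(OC)c(C(=O)OCc2ccccc2)c1OCc1ccccc1)C(=O)Cl | intermediate
19 | benzyl 6-(aroyloxy)-7,7-(ethylenedioxy)-4-methyl-5-oxo-3-(trimethylsilyloxy)oct-2-enoate (diastereomer and alkene-isomer mixture) | CC(C(=O)C(OC(=O)c1c(C)cc(OC)c(C(=O)OCc2ccccc2)c1OCc1ccccc1)C1(C)OCCO1)C(O[Si](C)(C)C)=CC(=O)OCc1ccccc1 | intermediate (not isolated)
20 | benzyl 5-(aroyloxy)-6-(2-hydroxyethoxy)-3,6-dimethyl-2,4-dioxocyclohexane-1-carboxylate (stereoisomer mixture, present as titanium alkoxide) | CC1C(=O)C(OC(=O)c2c(C)cc(OC)c(C(=O)OCc3ccccc3)c2OCc2ccccc2)C(C)(OCCO)C(C(=O)OCc2ccccc2)C1=O | intermediate (not isolated)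
21 | tribenzyl hypothamnolic acid: benzyl 5-(aroyloxy)-2,4-dihydroxy-3,6-dimethylbenzoate | COc1cc(C)c(C(=O)Oc2c(C)c(C(=O)OCc3ccccc3)c(O)c(C)c2O)c(OCc2ccccc2)c1C(=O)OCc1ccccc1 | intermediate
22 | hypothamnolic acid | COc1cc(C)c(C(=O)Oc2c(C)c(C(=O)O)c(O)c(C)c2O)c(O)c1C(=O)O | target

**Totals and risks**

Total step count: 15. Longest linear sequence: 11 steps (steps 4–8, then 10–15, from compound 6).

Steps most likely to fail:

1. Step 14. Acylation may stall at the hindered acid chloride, or the electron-poor dioxolane may ionise too slowly, so that TiCl4 instead attacks the benzyl groups or decomposes the diene. (Loss of the ring A benzyl ether alone would be harmless, since step 15 removes it anyway.) The fallback sets out from 5 and 18 and comes back at 21 by separating the two bond formations. Diene 5 is C-acylated by 18 without Lewis acid (CH2Cl2, −78 → 20 °C; aqueous NH4Cl), a known uncatalysed acylation of bis(silyloxy)dienes, to give benzyl 6-(aroyloxy)-7,7-(ethylenedioxy)-4-methyl-3,5-dioxooctanoate F1. The ketal is then hydrolysed (aqueous TFA, CH2Cl2) to benzyl 6-(aroyloxy)-4-methyl-3,5,7-trioxooctanoate F2. Under the same acid F2 should close by intramolecular aldol condensation of C2 onto the C7 ketone and dehydrate to 21, the classical cyclisation of a 3,5,7-tricarbonyl ester to a resorcylate.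

2. Step 11. Ketal closure may be blocked by the bulky aroyloxy group next to the ketone, or the silyl triflate may be consumed in enol silylation. The fallback sets out from 14 (and uses 12) and comes back at 16 by forming the ketal while the α-substituent is small and attaching ring A last. Chloride 14 is displaced with KOAc (DMF) to give allyl 2-acetoxy-3-oxobutanoate F3. Ketalisation (TMSOCH2CH2OTMS, TMSOTf cat.) gives allyl 2-acetoxy-3,3-(ethylenedioxy)butanoate F4. The acetate is removed by transesterification (K2CO3, allyl alcohol, which keeps the ester as allyl) to give allyl 2-hydroxy-3,3-(ethylenedioxy)butanoate F5. Acid 12 is converted with (COCl)2 and catalytic DMF to 2-(benzyloxy)-3-(benzyloxycarbonyl)-4-methoxy-6-methylbenzoyl chloride F6, and acylation of F5 with F6 (DMAP, Et3N, CH2Cl2) gives 16.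

3. Step 6. The chelated, ester-deactivated phenol may react sluggishly at the position flanked by hydroxyl and methyl, leaving hydroxymethyl or diarylmethane by-products. The fallback sets out from 7 and comes back at 10 by reversing the order of formylation and methylation. The more electron-rich diol 7 undergoes Vilsmeier–Haack formylation (POCl3, DMF, MeCN, 0 °C → rt; aqueous hydrolysis) at one of its two equivalent positions to give benzyl 3-formyl-2,6-dihydroxy-4-methylbenzoate F7. One equivalent of MeI with K2CO3 (acetone) should then methylate the hydroxyl para to the formyl group, because the other hydroxyl is flanked by two carbonyls and strongly chelated, as in the selective 4-O-alkylation of 2,4-dihydroxybenzaldehydes; this gives 10.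

**Further compounds**

F1 | step 14 | benzyl 6-(aroyloxy)-7,7-(ethylenedioxy)-4-methyl-3,5-dioxooctanoate (diastereomer mixture) | CC(C(=O)CC(=O)OCc1ccccc1)C(=O)C(OC(=O)c1c(C)cc(OC)c(C(=O)OCc2ccccc2)c1OCc1ccccc1)C1(C)OCCO1
F2 | step 14 | benzyl 6-(aroyloxy)-4-methyl-3,5,7-trioxooctanoate (diastereomer mixture) | CC(=O)C(OC(=O)c1c(C)cc(OC)c(C(=O)OCc2ccccc2)c1OCc1ccccc1)C(=O)C(C)C(=O)CC(=O)OCc1ccccc1
F3 | step 11 | allyl 2-acetoxy-3-oxobutanoate (racemic) | CC(=O)OC(C(C)=O)C(=O)OCC=C
F4 | step 11 | allyl 2-acetoxy-3,3-(ethylenedioxy)butanoate (racemic) | CC(=O)OC(C(=O)OCC=C)C1(C)OCCO1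
F5 | step 11 | allyl 2-hydroxy-3,3-(ethylenedioxy)butanoate (racemic) | OC(C(=O)OCC=C)C1(C)OCCO1
F6 | step 11 | 2-(benzyloxy)-3-(benzyloxycarbonyl)-4-methoxy-6-methylbenzoyl chloride | COc1cc(C)c(C(Cl)=O)c(OCc2ccccc2)c1C(=O)OCc1ccccc1
F7 | step 6 | benzyl 3-formyl-2,6-dihydroxy-4-methylbenzoate | Cc1cc(O)c(C(=O)OCc2ccccc2)c(O)c1C=O
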